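The runs were generated by integration on assumed constants; scatter was added.

How much Prd is left in the beta run at 110 min, when the runs so far stop at 18 min? Beta has the charge of theta, so you are asking what theta does long after its last reading.

common to all: Cat 0.100 mM

| charge | Sub | Rgt | time |
|---|---|---|---|
| theta | 50.0 mM | 150 mM |  |
| zeta | 20.0 mM | 120 mM |  |
| delta | 50.0 mM | 220 mM |  |
| eta | 75.0 mM | 150 mM |  |
| beta | 50.0 mM | 150 mM | 110 min |

| run | time / min | [Prd] / mM |
|---|---|---|
| theta run | 3.0 | 8.1 |
| theta run | 6.0 | 14.6 |
| theta run | 9.0 | 19.5 |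
| theta run | 12 | 20.3 |
| theta run | 15 | 22.9 |
| theta run | 18 | 23.6 |
| zeta run | 3.0 | 3.0 |
| zeta run | 6.0 | 4.9 |
| zeta run | 9.0 | 6.9 |
| zeta run | 12 | 7.9 |
| zeta run | 15 | 9.2 |
| zeta run | 18 | 9.0 |
| delta run | 3.0 | 12.1 |
| delta run | 6.0 | 18.6 |
| delta run | 9.0 | 22.1 |
| delta run | 12 | 23.7 |
| delta run | 15 | 24.2 |
| delta run | 18 | 22.8 |
| eta run | 3.0 | 13.5 |
| eta run | 6.0 | 21.4 |
| eta run | 9.0 | 26.5 |
| eta run | 12 | 30.1 |
| eta run | 15 | 33.7 |
| eta run | 18 | 34.5 |

(standard deviation of a reading: 0.4 mM)

- the power of [Sub] that the first rate follows, about the charge of the theta run; measure it at two percent of Sub made into Prd (one fixed amount of Prd, the same in the runs compared)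
- the power of [Rgt] that the first rate follows, about the charge of the theta run; measure it at two percent of Sub made into Prd
- Prd in the beta run at 110 min, as a share of the Sub charged

- Overall: Sub + Rgt -> Prd, with Cat as catalyst.
- Constant volume, constant temperature.
- An order is taken over about fifteen percent of the charge, up and down.

Let f be the Prd as a fraction of the Sub charged.

1. First estimate: the curves flatten near half, so beta should end near there. But delta reads 24.2 mM at 15 min and 22.8 mM at 18 min. That drop of 1.40 mM stands against 0.566 mM of scatter on a difference. I therefore read a peak: Prd is lost while it is made.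

2. Powers: at 6.0 min, eta over theta reads 1.47 with Sub at 1.50 times. At 3.0 min, delta over theta reads 1.49 with Rgt at 1.47 times. I take the first power of each. Delta's readings top out at 15 min, while theta's still climb at nearly the same height, so I let the loss follow Rgt too.

3. A peak at f = 0.5 fits consecutive reactions with making twice as fast as losing. Let u be the exponential of minus loss constant times Rgt times time. Then the Sub share is u times u, and f = 2u(1 − u). The peak stands at u = 0.5, at time ln(2) over constant times Rgt.

Objection: Rgt falls. If the loss takes one Rgt as well, 2(1 − u) charges of Rgt are used, which is one charge at the peak, so the average Rgt up to the peak lies about 0.5 charge below the start. Delta's peak, as read at 15 min, then gives 0.237 M⁻¹ min⁻¹. This is the loss constant, the fraction of Prd lost per minute per unit of Rgt.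

4. By this estimate beta peaks near 23.4 min, with a quarter of the charge lost. Count the remaining Sub with Prd as g = 0.750. Rgt left is then 1 + g charges, and g/(1 + g) shrinks at 0.0118 min⁻¹.

Objection: g overstates the Prd exposed, while the balance of step 3 puts Rgt at the peak at 2 charges, not 1.75. These errors pull opposite ways, so I keep the estimate: 18.1%.

5. The forecast gives a power of 1 in Sub (0.8 to 1.25), a power of 1 in Rgt (0.75 to 1.3), and 50% (46% to 57%): “The catalyst is therefore dead by 110 min”. We agree on the powers, but my share is lower.

6. The flask gives a power of 1.0 in Sub, a power of 1.0 in Rgt, and 17.5% in the beta run.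

    2 Cat ⇌ Cat2, settled at all times (34600 M⁻¹)
    Cat + Sub + Rgt → Prd + Cat (7680 M⁻² min⁻¹)
    Sub + Rgt → Prd (0.2262 M⁻¹ min⁻¹)
    Prd + Rgt → Sid (0.2598 M⁻¹ min⁻¹)

The conversion of Prd and Rgt into Sid is the reason for the low share: the beta run without it gives 99.6% instead of 17.5%. Counting its Sub as spent, beta holds about 58.8 mM of Rgt at 110 min, so the loss constant has its Prd still shrinking at 0.0139 min⁻¹. In the eta run, Prd at a quarter of the charge needs u = 0.854, so the constant, with Rgt averaged, puts that at 4.81 min, and the eta run reaches it at 4.96 min.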